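Atom numbers are those of the target: O1 to C8a for the 7-methoxycoumarin (benzene ring A) and O1' to C8a' for the 5,7-dihydroxycoumarin (benzene ring B).

## Analysis of the target

The target 21 (C19H12O8) consists of two 2H-chromen-2-one units joined by a single oxygen between C8 and C8'. It has no stereocenter, and the diaryl ether axis is not expected to be configurationally stable, so the problem is one of constitution only. The sensitive groups are the two lactones (opened by hydroxide or alkoxide), the enoate bonds C3=C4 and C3'=C4' (reduced by hydrogenation, open to conjugate addition), and the free hydroxyls at C5' and C7' on an electron-rich ring. The single methyl ether at C7 has to survive while two other phenol oxygens are unmasked. The first difficulty is the ether itself: C8 lies between the oxygen-bearing C7 and C8a, and C8' between C7' and C8a', so any aryl–oxygen coupling would have to form a tetra-ortho-substituted, electron-rich diaryl ether. The second is that C4a' has an oxygen-bearing carbon on each side (C5' and C8a'), so the ring B pyranone can close in two directions unless these oxygens are differentiated. The strategy rests on ring A: three contiguous oxygens at C8a, C8 and C7, then unsubstituted C6 and C5, then carbon-substituted C4a. This reads as a 1,2,3-trioxygenated four-carbon diene (C8a–C8–C7–C6) joined to a two-carbon alkyne (C5–C4a) that brings the future C4 as a carboxyl carbon. Ring A can then be built after the C8–O bond, which is made at a tetrahedral carbon.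

## Retrosynthetic reasoning

**21 from 20.** The two O–benzyl bonds at C5' and C7' are cut last. A free C5' hydroxyl would compete for the lactone at C4a', and free phloroglucinol-type phenols would not survive the earlier oxidations and bases. Hydrogenolysis is set aside because of the two enoate double bonds, so the forward step has to be a Lewis-acid cleavage that tells benzyl from methyl.

**20 from 18.** Both pyranones are cut at C3=C4 with O1–C2 and at C3'=C4' with O1'–C2'. This leads back to the bis-salicylaldehyde 18 and two two-carbon ester ylide units. Closing both lactones in one operation saves steps. In ring B only the C8a' oxygen is free, so the direction of closure is fixed. The forward reaction has to deliver or equilibrate to the Z-cinnamates of 19.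

**18 from 17 and 16.** The C4a'–C4' bond is cut. The formyl carbon is introduced ortho to the ring B phenol that is set free from its acetal in 16. A phenoxide-directed ortho-formylation is chosen because C4a' is the only free ortho position of either phenol in 17. The formyl group of 1 cannot serve here, because it is consumed in making the C8' oxygen.

**16 from 15 and 14.** This is an oxidation-state adjustment at C4: the ester of 14 is taken to the aldehyde through alcohol 15. It precedes acetal removal because the ortho-hydroxy, para-methoxy benzylic alcohol 15 would ionize under acid.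

**14 from 10 and 11.** Ring A is cut at C5–C6 and C4a–C8a, giving diene 10 and alkyne 11. This is preferred to any cut of the ether bond because the cycloaddition delivers the arene with its three oxygens already differentiated (hydroxyl at C8a, aryloxy at C8, methoxy at C7) and with the C4 carbon in place. The forward reaction must be regioselective, with the ester next to the new hydroxyl, and must aromatize with retention of the C8a oxygen.

**10 from 9 and 8.** The diene is unravelled at its O–Si and enol O–methyl bonds to the β-keto ester 8. The enol methyl group installed here is the C7 methyl ether of the target, so no phenol has to be methylated selectively later.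

**8 from 5 and 7, and 7 from 6.** The O–C8 bond is cut while C8 is still the tetrahedral α-carbon of a keto ester. An O–H insertion of the carbenoid from 7 into phenol 5 replaces a hindered aryl–oxygen coupling. Diazo ester 7 comes from 6 by diazo transfer.

**5 from 3, 2 and 1.** The C8'–O bond is traced to the aryl–CHO bond of 3 through a Baeyer–Villiger oxidation. The protecting pattern of 3 follows from hydrogen-bond differentiation in 1: benzyl on the future C7' and C5' oxygens, and an acid-labile acetal on the future O1'.

## Alternatives that were turned down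

**Alternative 1:** Ring B is grown by a Danheiser benzannulation on the carbon that already carries the ether. The racemic cyclobutenone A1 and the silyloxyalkyne A2 are heated. Electrocyclic opening of A1 to a vinylketene, ketene–alkyne (2+2) addition (C4a'–C8a' and C5'–C6'), a second ring opening and 6π closure (C8'–C8a') would give phenol A3.
- For it: ring A arrives as a finished coumarin, the route is convergent, and A3 has only the future O1' free. The silyl groups would come off with fluoride, well away from the methyl ether. On protecting-group economy and on mildness of the final deprotection this alternative is stronger than the chosen route.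
- Against it: A1 is the silyl enol ether of a cyclobutane-1,3-dione with an aryloxy group on its sp3 carbon. It has an acidic ring hydrogen, is hydrolytically fragile and has no short, dependable preparation. A2 is itself a multistep reagent. After A3, formylation, Wittig–lactonization and desilylation are still needed.
- Comparison: the risk sits in the precursor as well as in a four-stage pericyclic cascade. The chosen route reaches 10 by standard operations from commodity materials and keeps the uncertainty in one cycloaddition.

**Alternative 2:** Ring A is made at the cyclohexane-1,3-dione level and aromatized late. KOtBu would cyclize keto ester A4 by attack of the aryloxymethyl carbon (C8) on the ester carbon (C8a) to give dione A5.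
- For it: the ether bond comes from simple alkylation of a phenoxide with an α-halo ketone, the ring closure is a textbook Dieckmann-type condensation, and the symmetric dione raises no regiochemical question. On certainty of the key step it is stronger than a hindered Diels–Alder reaction.
- Against it: ring A is formed at the wrong oxidation level. A5 still needs desymmetrizing mono-O-methylation, dehydrogenation to the arene in the presence of benzyl ethers and an electron-rich ring B, ortho-formylation and a second Wittig–lactonization. The base step also exposes the ring B lactone and its enoate to alkoxide and to enolates (ring opening, conjugate addition at C4').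
- Comparison: the chosen cycloaddition delivers arene, methyl ether, free hydroxyl and the C4 carbon in one step, and both pyranones are then closed together.

**Alternative 3:** O1' is installed last by anodic dehydrogenative lactonization. Oxidation of the (Z)-cinnamic acid A6 would make the carboxylate bond to the one free ortho carbon (O1'–C8a') and give A7, which is the same compound as 20.
- For it: ring B needs no oxygen at C8a' beforehand, so the acetal protecting group, its removal and the directed formylation all disappear. On step count after the ether is in place it is potentially stronger.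
- Against it: A6 contains three electron-rich aryl ether rings and two benzyl ethers of similar oxidation potential, so radical-cation formation is unlikely to be site-selective. C8a' is ortho to one oxygen only and meta to both benzyloxy groups, whereas C6' is flanked by two. Kolbe-type decarboxylation competes at the anode, and the acid must be held in the disfavoured Z geometry. The hindered C8–O–C8' ether must still be made by other means.
- Comparison: the chosen route carries O1' from the starting aldehyde and never has to oxidize a C–H bond on a polyoxygenated ring.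

Key step: step 8

Remark on the chemistry: 9 and 10 are carried as mixtures of double-bond isomers; both geometries lead to the same arene, so none is assigned.

## Route

Step 1
Reactants: 1 2,4,6-trihydroxybenzaldehyde
Product: 2 2,4-bis(benzyloxy)-6-hydroxybenzaldehyde
Conditions: BnBr (2.1 equiv), K2CO3, DMF, 0 °C to rt
Reagents that add atoms: benzyl bromide, BrCc1ccccc1
Why: Williamson etherification; the hydroxyl para to the formyl group and one ortho hydroxyl react, while the last ortho hydroxyl is held in a hydrogen bond to the aldehyde and is alkylated much more slowly, the usual differentiation in 2,4,6-trihydroxyaryl carbonyl compounds.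

Step 2
Reactants: 2 2,4-bis(benzyloxy)-6-hydroxybenzaldehyde
Product: 3 2,4-bis(benzyloxy)-6-(methoxymethoxy)benzaldehyde
Conditions: NaH, MOMCl, DMF, 0 °C to rt
Reagents that add atoms: chloromethyl methyl ether, COCCl
Why: O-alkylation of the chelated phenol after full deprotonation; the acetal is stable to base, hydride, buffered peracid and heat and is later removed by dilute acid without loss of benzyl ethers.

Step 3
Reactants: 3 2,4-bis(benzyloxy)-6-(methoxymethoxy)benzaldehyde
Product: 5 2,4-bis(benzyloxy)-6-(methoxymethoxy)phenol, via aryl formate 4 (not isolated)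
Conditions: mCPBA, Na2HPO4, CH2Cl2, 0 °C to rt; then K2CO3 (cat.), MeOH, rt
Reagents that add atoms: 3-chloroperoxybenzoic acid, OOC(=O)c1cccc(Cl)c1
Why: Baeyer–Villiger oxidation in which the electron-rich trioxygenated aryl group migrates, followed by methanolysis of the formate; the buffer protects the acetal.

Step 4
Reactants: 6 methyl acetoacetate
Product: 7 methyl 2-diazo-3-oxobutanoate
Conditions: 4-acetamidobenzenesulfonyl azide, Et3N, MeCN, 0 °C to rt
Reagents that add atoms: 4-acetamidobenzenesulfonyl azide, CC(=O)Nc1ccc(cc1)S(=O)(=O)N=[N+]=[N-]
Why: Regitz diazo transfer to the active methylene of a β-keto ester.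

Step 5
Reactants: 5 2,4-bis(benzyloxy)-6-(methoxymethoxy)phenol; 7 methyl 2-diazo-3-oxobutanoate
Product: 8 methyl 2-[2,4-bis(benzyloxy)-6-(methoxymethoxy)phenoxy]-3-oxobutanoate (racemic)
Conditions: Rh2(OAc)4 (1 mol %), PhH, 80 °C, slow addition of 7
Reagents that add atoms: none
Why: Dirhodium carbenoid O–H insertion of a phenol (oxonium ylide, then proton shift); the O–C8 bond forms at a tetrahedral carbon, so the two ortho substituents of the phenol hinder it far less than they would an aryl–oxygen coupling.

Step 6
Reactants: 8 methyl 2-[2,4-bis(benzyloxy)-6-(methoxymethoxy)phenoxy]-3-oxobutanoate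
Product: 9 methyl 2-[2,4-bis(benzyloxy)-6-(methoxymethoxy)phenoxy]-3-methoxybut-2-enoate (E/Z mixture)
Conditions: Me2SO4, K2CO3, DMF, rt
Reagents that add atoms: dimethyl sulfate, COS(=O)(=O)OC
Why: O-alkylation of a β-keto ester enolate by a hard methylating agent in a dipolar aprotic solvent; the carbon terminus is already trisubstituted and shielded by the 2,6-disubstituted aryloxy group, and the basic conditions spare the acetal that an acid-catalysed enol ether formation would cleave.

Step 7
Reactants: 9 methyl 2-[2,4-bis(benzyloxy)-6-(methoxymethoxy)phenoxy]-3-methoxybut-2-enoate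
Product: 10 2-[2,4-bis(benzyloxy)-6-(methoxymethoxy)phenoxy]-1,3-dimethoxy-1-(trimethylsilyloxy)buta-1,3-diene
Conditions: LiN(iPr)2, THF, −78 °C; Me3SiCl, −78 °C to rt; pentane, filtration, no aqueous work-up
Reagents that add atoms: chlorotrimethylsilane, C[Si](C)(C)Cl
Why: γ-Deprotonation of the β-methoxy enoate (the α-carbon bears no hydrogen) and O-silylation of the dienolate, the standard preparation of mixed methyl trimethylsilyl ketene acetal dienes.

Step 8
Reactants: 10 2-[2,4-bis(benzyloxy)-6-(methoxymethoxy)phenoxy]-1,3-dimethoxy-1-(trimethylsilyloxy)buta-1,3-diene; 11 methyl propiolate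
Product: 14 methyl 3-[2,4-bis(benzyloxy)-6-(methoxymethoxy)phenoxy]-2-hydroxy-4-methoxybenzoate, via cyclohexadiene cycloadduct 12 (not isolated), via aryl trimethylsilyl ether 13 (not isolated)
Conditions: 11 (3 equiv), PhMe, 90 °C, sealed tube; then K2CO3 (cat.), MeOH, rt
Reagents that add atoms: none
Why: This is a normal-electron-demand Diels–Alder reaction of an oxygenated ketene acetal diene with an alkynoate, the established route from such dienes to salicylates. The largest HOMO coefficient of 10 lies at its unsubstituted terminus (future C6), pushed by the ketene acetal oxygens at C8a and the methoxy group at C7, and the largest LUMO coefficient of 11 lies at its β-carbon, so C5–C6 leads and C4a–C8a follows in a concerted, asynchronous (4+2) addition that closes the six-membered carbocycle of ring A intermolecularly. Adduct 12 is a cyclohexa-1,4-diene with a doubly allylic CH2 at C6 and a mixed ketal at C8a; 1,4-elimination of methanol gives silyl ether 13, and methanolysis of the O–Si bond gives phenol 14, held by a hydrogen bond to the ester. Any 12 that survives heating converges on 14 in the same work-up, since desilylation of the ketal gives a hemiketal that expels methanol and tautomerizes. No stereocenter remains, because the ketal carbon of 12 is formed racemic and is flattened on aromatization. The selectivity needed is regiochemical (ester next to the new hydroxyl), and it rests on the matched polarization of the two partners; the aryloxy group on C8 shares its lone pair with its own ring and is cross-conjugated to the reacting terminus, so it should not overturn this. The bulky aryloxy group sits on an inner diene carbon, points away from the dienophile and favours the s-cis conformer.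

Step 9
Reactants: 14 methyl 3-[2,4-bis(benzyloxy)-6-(methoxymethoxy)phenoxy]-2-hydroxy-4-methoxybenzoate
Product: 15 2-[2,4-bis(benzyloxy)-6-(methoxymethoxy)phenoxy]-6-(hydroxymethyl)-3-methoxyphenol
Conditions: LiAlH4, THF, 0 °C to rt; aqueous potassium sodium tartrate
Reagents that add atoms: none
Why: Hydride reduction of the ester to the primary alcohol; acetal, benzyl ethers and diaryl ether are inert, and the neutral work-up avoids ionization of the acid-labile ortho-hydroxy benzylic alcohol.

Step 10
Reactants: 15 2-[2,4-bis(benzyloxy)-6-(methoxymethoxy)phenoxy]-6-(hydroxymethyl)-3-methoxyphenol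
Product: 16 3-[2,4-bis(benzyloxy)-6-(methoxymethoxy)phenoxy]-2-hydroxy-4-methoxybenzaldehyde
Conditions: activated MnO2, CH2Cl2, rt
Reagents that add atoms: none
Why: Selective benzylic oxidation, well established for 2-hydroxybenzyl alcohols to salicylaldehydes; the aldehyde is stabilized by hydrogen bonding to the phenol and is not oxidized further.

Step 11
Reactants: 16 3-[2,4-bis(benzyloxy)-6-(methoxymethoxy)phenoxy]-2-hydroxy-4-methoxybenzaldehyde
Product: 17 3-[2,4-bis(benzyloxy)-6-hydroxyphenoxy]-2-hydroxy-4-methoxybenzaldehyde
Conditions: 3 M aq. HCl, THF, 50 °C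
Reagents that add atoms: none
Why: Acid hydrolysis of the methoxymethyl aryl ether; benzyl ethers, the methyl ether, the diaryl ether and the aldehyde tolerate dilute aqueous acid.

Step 12
Reactants: 17 3-[2,4-bis(benzyloxy)-6-hydroxyphenoxy]-2-hydroxy-4-methoxybenzaldehyde
Product: 18 4,6-bis(benzyloxy)-3-(3-formyl-2-hydroxy-6-methoxyphenoxy)-2-hydroxybenzaldehyde
Conditions: MgCl2, Et3N, (CH2O)n, MeCN, reflux; then 1 M HCl
Reagents that add atoms: formaldehyde (as paraformaldehyde), C=O
Why: Magnesium phenoxide-mediated ortho-formylation (Casnati–Skattebøl), in which a second formaldehyde oxidizes the benzylic alkoxide by hydride transfer; the ring A phenol has both ortho positions occupied and the ring B phenol has only C4a' free, so one formyl group enters at one site.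

Step 13
Reactants: 18 4,6-bis(benzyloxy)-3-(3-formyl-2-hydroxy-6-methoxyphenoxy)-2-hydroxybenzaldehyde
Product: 20 5,7-bis(benzyloxy)-8-[(7-methoxy-2-oxo-2H-chromen-8-yl)oxy]-2H-chromen-2-one, via bis-cinnamate diester 19 (not isolated)
Conditions: Ph3P=CHCO2Et (2.5 equiv), PhNEt2, reflux (about 215 °C)
Reagents that add atoms: ethyl (triphenylphosphoranylidene)acetate, CCOC(=O)C=P(c1ccccc1)(c1ccccc1)c1ccccc1
Why: Double Wittig olefination with an ester-stabilized ylide, then thermal E to Z equilibration and lactonization with loss of ethanol in the same pot, the classical coumarin synthesis from salicylaldehydes; on ring B only the C8a' oxygen is free, so the pyranone closes in one direction.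

Step 14
Reactants: 20 5,7-bis(benzyloxy)-8-[(7-methoxy-2-oxo-2H-chromen-8-yl)oxy]-2H-chromen-2-one
Product: 21 5,7-dihydroxy-8-[(7-methoxy-2-oxo-2H-chromen-8-yl)oxy]-2H-chromen-2-one
Conditions: BCl3, C6HMe5, CH2Cl2, −78 °C; then H2O
Reagents that add atoms: none
Why: Lewis-acid cleavage of aryl benzyl ethers at low temperature with pentamethylbenzene as trap for the benzyl cation; the benzyl–oxygen bonds ionize far faster than the methyl–oxygen bond at C7, the enoate double bonds are untouched, and the trap prevents C-benzylation of ring B.

## Compound list

1 | 2,4,6-trihydroxybenzaldehyde | O=Cc1c(O)cc(O)cc1O | starting material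
2 | 2,4-bis(benzyloxy)-6-hydroxybenzaldehyde | O=Cc1c(O)cc(OCc2ccccc2)cc1OCc1ccccc1 | intermediate
3 | 2,4-bis(benzyloxy)-6-(methoxymethoxy)benzaldehyde | COCOc1cc(OCc2ccccc2)cc(OCc2ccccc2)c1C=O | intermediate
4 | 2,4-bis(benzyloxy)-6-(methoxymethoxy)phenyl formate (not isolated) | O=COc1c(OCOC)cc(OCc2ccccc2)cc1OCc1ccccc1 | intermediate
5 | 2,4-bis(benzyloxy)-6-(methoxymethoxy)phenol | Oc1c(OCOC)cc(OCc2ccccc2)cc1OCc1ccccc1 | intermediate
6 | methyl acetoacetate | COC(=O)CC(C)=O | starting material
7 | methyl 2-diazo-3-oxobutanoate | COC(=O)C(=[N+]=[N-])C(C)=O | intermediate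
8 | methyl 2-[2,4-bis(benzyloxy)-6-(methoxymethoxy)phenoxy]-3-oxobutanoate (racemic) | COC(=O)C(Oc1c(OCOC)cc(OCc2ccccc2)cc1OCc1ccccc1)C(C)=O | intermediate
9 | methyl 2-[2,4-bis(benzyloxy)-6-(methoxymethoxy)phenoxy]-3-methoxybut-2-enoate (E/Z mixture) | COC(=O)C(Oc1c(OCOC)cc(OCc2ccccc2)cc1OCc1ccccc1)=C(C)OC | intermediate
10 | 2-[2,4-bis(benzyloxy)-6-(methoxymethoxy)phenoxy]-1,3-dimethoxy-1-(trimethylsilyloxy)buta-1,3-diene (ketene acetal geometry not defined) | COC(O[Si](C)(C)C)=C(Oc1c(OCOC)cc(OCc2ccccc2)cc1OCc1ccccc1)C(OC)=C | intermediate
11 | methyl propiolate | C#CC(=O)OC | starting material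
12 | methyl 5-[2,4-bis(benzyloxy)-6-(methoxymethoxy)phenoxy]-4,6-dimethoxy-6-(trimethylsilyloxy)cyclohexa-1,4-diene-1-carboxylate (racemic, not isolated) | COC(=O)C1=CCC(OC)=C(Oc2c(OCOC)cc(OCc3ccccc3)cc2OCc2ccccc2)C1(OC)O[Si](C)(C)C | intermediate
13 | methyl 3-[2,4-bis(benzyloxy)-6-(methoxymethoxy)phenoxy]-4-methoxy-2-(trimethylsilyloxy)benzoate (not isolated) | COC(=O)c1ccc(OC)c(Oc2c(OCOC)cc(OCc3ccccc3)cc2OCc2ccccc2)c1O[Si](C)(C)C | intermediate
14 | methyl 3-[2,4-bis(benzyloxy)-6-(methoxymethoxy)phenoxy]-2-hydroxy-4-methoxybenzoate | COC(=O)c1ccc(OC)c(Oc2c(OCOC)cc(OCc3ccccc3)cc2OCc2ccccc2)c1O | intermediate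
15 | 2-[2,4-bis(benzyloxy)-6-(methoxymethoxy)phenoxy]-6-(hydroxymethyl)-3-methoxyphenol | OCc1ccc(OC)c(Oc2c(OCOC)cc(OCc3ccccc3)cc2OCc2ccccc2)c1O | intermediate
16 | 3-[2,4-bis(benzyloxy)-6-(methoxymethoxy)phenoxy]-2-hydroxy-4-methoxybenzaldehyde | O=Cc1ccc(OC)c(Oc2c(OCOC)cc(OCc3ccccc3)cc2OCc2ccccc2)c1O | intermediate
17 | 3-[2,4-bis(benzyloxy)-6-hydroxyphenoxy]-2-hydroxy-4-methoxybenzaldehyde | O=Cc1ccc(OC)c(Oc2c(O)cc(OCc3ccccc3)cc2OCc2ccccc2)c1O | intermediate
18 | 4,6-bis(benzyloxy)-3-(3-formyl-2-hydroxy-6-methoxyphenoxy)-2-hydroxybenzaldehyde | O=Cc1ccc(OC)c(Oc2c(O)c(C=O)c(OCc3ccccc3)cc2OCc2ccccc2)c1O | intermediate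
19 | ethyl 3-{4,6-bis(benzyloxy)-3-[3-(3-ethoxy-3-oxoprop-1-en-1-yl)-2-hydroxy-6-methoxyphenoxy]-2-hydroxyphenyl}prop-2-enoate (E/Z mixture at both double bonds, not isolated) | CCOC(=O)C=Cc1ccc(OC)c(Oc2c(O)c(C=CC(=O)OCC)c(OCc3ccccc3)cc2OCc2ccccc2)c1O | intermediate
20 | 5,7-bis(benzyloxy)-8-[(7-methoxy-2-oxo-2H-chromen-8-yl)oxy]-2H-chromen-2-one | COc1ccc2ccc(=O)oc2c1Oc1c(OCc2ccccc2)cc(OCc2ccccc2)c2ccc(=O)oc12 | intermediate
21 | 5,7-dihydroxy-8-[(7-methoxy-2-oxo-2H-chromen-8-yl)oxy]-2H-chromen-2-one | COc1ccc2ccc(=O)oc2c1Oc1c(O)cc(O)c2ccc(=O)oc12 | target

## Step count and least certain steps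

Total step count: 14. Longest linear sequence: 13 steps (1 to 21 through steps 1 to 3 and 5 to 14); step 4 is a one-step branch.

**Step 8 (key step).** The cycloaddition at the congested, fully oxygenated diene may be slow, so that protodesilylation of the ketene acetal back to 9 outruns it. The aryloxy donor on the central carbon may also erode the regiocontrol. Fallback: from 10, methyl acrylate (C=CC(=O)OC) replaces the alkyne. Alkenes are the more reactive dienophiles, and the terminal CH2 leaves no regiochemical choice. Heating in PhMe should give the cyclohexene cycloadduct F1. K2CO3 in MeOH should unmask its ketal to the cyclic β-keto ester F2. Dehydrogenation of F2 with DDQ in dioxane should give the salicylate, so the fallback returns to the route at 14.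

**Step 6.** Methylation may go to carbon at the doubly activated position, or the acetyl group may be lost by retro-Claisen cleavage under the basic conditions. Fallback: from 8, no enol methyl ether is made.
- Me3SiCl with Et3N should give the silyl enol ether F3.
- LiN(iPr)2 with Me3SiCl should give the bis(silyloxy) diene F4.
- Cycloaddition of F4 with 11 should give cycloadduct F5, which on methanolic work-up aromatizes to the dihydroxybenzoate F6.
- The hydroxyl para to the ester, which is not hydrogen-bonded, is then methylated selectively with MeI and K2CO3 in acetone, and the fallback returns at 14.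

**Step 5.** The hindered phenol may capture the carbenoid slowly, so that it is diverted to addition to the electron-rich rings, to ylide formation at ether oxygens or to dimerization. Fallback: from 5, the phenoxide is alkylated in an SN2 reaction with commercial methyl 2-chloro-3-oxobutanoate (COC(=O)C(Cl)C(C)=O) using K2CO3 in acetone. This returns at 8 and makes step 4 unnecessary.

**Step 13.** E to Z isomerization may be incomplete at the hindered ring B arm, so that lactonization stalls at an open hydroxycinnamate. Benzyl groups may also migrate at the high temperature. Fallback: from 18, both phenols are acylated with ketenylidenetriphenylphosphorane (O=C=C=P(c1ccccc1)(c1ccccc1)c1ccccc1) in PhMe at reflux to give the bis(phosphoranylideneacetate) ester F7. Its intramolecular Wittig reactions can only give the cis ring olefins, so it returns at 20 at a much lower temperature.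

**Step 14.** The methyl ether at C7 may be cleaved along with the benzyl ethers, or the benzyl cation may attack C6' of the liberated ring B. Fallback: from 20, the O–benzyl bonds are cleaved reductively by hydrogenolysis (H2, Pd/C, EtOAc, rt, stopped after two equivalents). This mechanism cannot touch a methyl ether and returns directly at 21. Saturation of the pyranone double bonds is the process to watch.

## Further compounds

F1 | step 8 | methyl 3-[2,4-bis(benzyloxy)-6-(methoxymethoxy)phenoxy]-2,4-dimethoxy-2-(trimethylsilyloxy)cyclohex-3-ene-1-carboxylate (racemic, diastereomer mixture) | COC(=O)C1CCC(OC)=C(Oc2c(OCOC)cc(OCc3ccccc3)cc2OCc2ccccc2)C1(OC)O[Si](C)(C)C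
F2 | step 8 | methyl 3-[2,4-bis(benzyloxy)-6-(methoxymethoxy)phenoxy]-4-methoxy-2-oxocyclohex-3-ene-1-carboxylate (racemic) | COC(=O)C1CCC(OC)=C(Oc2c(OCOC)cc(OCc3ccccc3)cc2OCc2ccccc2)C1=O
F3 | step 6 | methyl 2-[2,4-bis(benzyloxy)-6-(methoxymethoxy)phenoxy]-3-(trimethylsilyloxy)but-2-enoate (E/Z mixture) | COC(=O)C(Oc1c(OCOC)cc(OCc2ccccc2)cc1OCc1ccccc1)=C(C)O[Si](C)(C)C
F4 | step 6 | 2-[2,4-bis(benzyloxy)-6-(methoxymethoxy)phenoxy]-1-methoxy-1,3-bis(trimethylsilyloxy)buta-1,3-diene (ketene acetal geometry not defined) | COC(O[Si](C)(C)C)=C(Oc1c(OCOC)cc(OCc2ccccc2)cc1OCc1ccccc1)C(O[Si](C)(C)C)=C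
F5 | step 6 | methyl 5-[2,4-bis(benzyloxy)-6-(methoxymethoxy)phenoxy]-6-methoxy-4,6-bis(trimethylsilyloxy)cyclohexa-1,4-diene-1-carboxylate (racemic) | COC(=O)C1=CCC(O[Si](C)(C)C)=C(Oc2c(OCOC)cc(OCc3ccccc3)cc2OCc2ccccc2)C1(OC)O[Si](C)(C)C
F6 | step 6 | methyl 3-[2,4-bis(benzyloxy)-6-(methoxymethoxy)phenoxy]-2,4-dihydroxybenzoate | COC(=O)c1ccc(O)c(Oc2c(OCOC)cc(OCc3ccccc3)cc2OCc2ccccc2)c1O
F0 | step 5 | none | none
F7 | step 13 | 3,5-bis(benzyloxy)-2-formyl-6-(3-formyl-6-methoxy-2-{[(triphenylphosphoranylidene)acetyl]oxy}phenoxy)phenyl (triphenylphosphoranylidene)acetate | O=Cc1ccc(OC)c(Oc2c(OC(=O)C=P(c3ccccc3)(c3ccccc3)c3ccccc3)c(C=O)c(OCc3ccccc3)cc2OCc2ccccc2)c1OC(=O)C=P(c1ccccc1)(c1ccccc1)c1ccccc1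
F0 | step 14 | none | none
A1 | alternative 1 | 4-[(7-methoxy-2-oxo-2H-chromen-8-yl)oxy]-3-(triisopropylsilyloxy)cyclobut-2-en-1-one (racemic) | COc1ccc2ccc(=O)oc2c1OC1C(=O)C=C1O[Si](C(C)C)(C(C)C)C(C)C
A2 | alternative 1 | (triisopropylsilyloxy)ethyne | C#CO[Si](C(C)C)(C(C)C)C(C)C
A3 | alternative 1 | 2-[(7-methoxy-2-oxo-2H-chromen-8-yl)oxy]-3,5-bis(triisopropylsilyloxy)phenol | COc1ccc2ccc(=O)oc2c1Oc1c(O)cc(O[Si](C(C)C)(C(C)C)C(C)C)cc1O[Si](C(C)C)(C(C)C)C(C)C
A4 | alternative 2 | methyl 6-{[5,7-bis(benzyloxy)-2-oxo-2H-chromen-8-yl]oxy}-5-oxohexanoate | COC(=O)CCCC(=O)COc1c(OCc2ccccc2)cc(OCc2ccccc2)c2ccc(=O)oc12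
A5 | alternative 2 | 2-{[5,7-bis(benzyloxy)-2-oxo-2H-chromen-8-yl]oxy}cyclohexane-1,3-dione | O=C1CCCC(=O)C1Oc1c(OCc2ccccc2)cc(OCc2ccccc2)c2ccc(=O)oc12
A6 | alternative 3 | (2Z)-3-{2,4-bis(benzyloxy)-5-[(7-methoxy-2-oxo-2H-chromen-8-yl)oxy]phenyl}prop-2-enoic acid | COc1ccc2ccc(=O)oc2c1Oc1cc(/C=C\C(O)=O)c(OCc2ccccc2)cc1OCc1ccccc1
A7 | alternative 3 | 5,7-bis(benzyloxy)-8-[(7-methoxy-2-oxo-2H-chromen-8-yl)oxy]-2H-chromen-2-one | COc1ccc2ccc(=O)oc2c1Oc1c(OCc2ccccc2)cc(OCc2ccccc2)c2ccc(=O)oc12
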